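The numbers of this flask were drawn at random within sensible limits.

5 questions stand on 4 set-ups with one charge.

in all of them: starting material 0.25 M; partner 0.250 M; protic impurity 0.125 M; free catalyst 1.2 mM

| flask | second substrate | remark | time |
|---|---|---|---|
| autumn | 0.250 M | one stirred flow tank at steady state, fed with the mixture as stated, mean residence time 50 min |  |
| summer | 0.250 M (fed, over 40.0 min) | a stirred flask in which second substrate is dosed at a steady rate over 40.0 min without added volume, worked up at 50 min | 50 min |
| midnight | 0.250 M | everything together in a closed stirred flask, run for 50 min | 50 min |
| noon | 0.250 M | a single well-mixed tank run continuously and read at steady state, 150 min in it on average |  |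

- the set-up with the highest amount of target at the outlet or at the end, in percent of the starting material put in ("none" if the first two lie within 2 percentage points) (autumn / summer / midnight / noon / none)
- amount of target at the outlet or at the end, in percent of the starting material put in, autumn
- amount of target at the outlet or at the end, in percent of the starting material put in, summer
- amount of target at the outlet or at the end, in percent of the starting material put in, midnight
- amount of target at the outlet or at the end, in percent of the starting material put in, noon

    starting material + free catalyst ⇌ catalyst intermediate A (K1 = 40 M⁻¹, k1 = 1.8 M⁻¹ s⁻¹)
    partner + catalyst intermediate A → free catalyst + target (k2 = 3.6 M⁻¹ s⁻¹)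
    second substrate + free catalyst ⇌ catalyst intermediate B (K3 = 2.3 M⁻¹, k3 = 7.1 M⁻¹ s⁻¹)
    partner + catalyst intermediate B → free catalyst + second product (k4 = 39 M⁻¹ s⁻¹)
    partner + protic impurity → quenched reagent (k5 = 0.0066 M⁻¹ s⁻¹)
    starting material + partner → uncatalysed product (k6 = 2.4 × 10⁻⁴ M⁻¹ s⁻¹)

1. What must be known well. Partner is the limiting reagent: 0.250 M against 0.625 M of things consuming it. If the whole partner charge reacts, target in percent of starting material is the fraction of partner reaching target, times partner charge over starting-material charge.

2. The uncatalysed step can go in this reckoning: at the charge it takes partner at 0.00360 min⁻¹, while quenching takes it at 0.0495 min⁻¹.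

3. Take the moment when half of the partner is spent, leaving 0.125 M. Catalyst intermediate A falls back at 0.0450 s⁻¹, while partner takes it at 0.450 s⁻¹, so at that moment that equilibrium constant can go. Catalyst intermediate B falls back at 3.09 s⁻¹ against 4.88 s⁻¹, so its constant stays.

4. Round one, summer, at the charge with no second substrate dosed yet. The catalyst cycle, binding plus partner's attack, gives 21.6 mM min⁻¹. Quenching takes 12.4 mM min⁻¹, so 63.6% of partner goes to the cycle. At that pace, half the partner lasts 3.68 min.

5. Round two puts this back. For that moment we estimate starting material at 0.171 M, protic impurity at 0.0795 M, and 0.0230 M of second substrate dosed. Of each bound second substrate, 61.2% goes on to second product. The cycle now runs at 13.1 mM min⁻¹, and target takes 75.4% of it. That gives the partner share φ, the fraction of partner going to target at that moment 58.1%, which we take for the whole run. Our summer yield is 58.1%. We expect summer ahead of midnight and reckon no tank.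

6. The forecast: best summer; autumn 42.2%, summer 59.5%, midnight 31.5%, noon 47%. Its ground: “Dosing keeps the second substrate low”. Its summer figure stands above ours.

7. The simulation: best summer; autumn 42.0%, summer 59.4%, midnight 31.2%, noon 46.9%. In summer at 50.0 min, partner stands at 0% of its charge. φ sends 0.105 M of partner elsewhere; the summer flask holds 0.0432 M of second product, 0.0545 M of quenched reagent and 0.00377 M of uncatalysed product.

8. The summer flask with 0.062 M of partner: φ, carried over unchanged, gives 14.4%. The computed flask gives 17.8%.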